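## Retrosynthetic overview
1. 45 ⇒ 42: the C11(20) oxirane (peracid), C6‑Cl/C5=C16 (ene‑type chlorination of C5=C6) and TMS removal come last.
2. 42 ⇒ 41: the C2–C3 bond and both carbinol centres come from a Ti(III)‑catalysed ring‑closing pinacol coupling. It closes the ten‑membered carbocycle, which is also the oxa‑bridged eight‑membered ring.
3. 41 ⇒ 23 + 37: the C9–C10 bond comes from a Hosomi–Sakurai union, which sets C9 and C10 and unveils C11=C20.
4. 23 ⇒ furfuryl alcohol + methyl glycolate + crotyl alcohol: Achmatowicz pyranone, then Ir‑catalysed allylic alkylation for C8–C17 (tetrasubstituted C8), then the lactone.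
5. 37 ⇒ cyclohexane‑1,3‑dione + allyl bromide (yeast desymmetrisation). Ring order: cyclohexane (bought) and dihydropyran → γ‑lactone → ten‑membered ring → oxirane.

Assumption: C1–C20 are the briarane locants of 45. C1 is the quaternary carbon bearing CH3‑15. C2/C3 are the diol carbons. C4‑O‑C8 is the ether bridge. C5=C16 is the exocyclic alkene. C6 bears Cl. C7‑O‑C19(=O)‑C17(CH3‑18) is the lactone. C9/C14 are the acetoxy carbons. C11/C20 form the oxirane. "As in 45" means the same spatial arrangement.

Abbreviations: TBS = t‑BuMe2Si, TBDPS = t‑BuPh2Si, TMS = Me3Si, DMP = Dess–Martin periodinane.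

## Route

Step 1
Reactants: 1 methyl glycolate
Product: 2 methyl 2-(TBDPS-oxy)acetate
Conditions: TBDPSCl, imidazole, DMF, 0 °C → rt
Reagents that add atoms: tert-butyl(chloro)diphenylsilane, CC(C)(C)[Si](Cl)(c1ccccc1)c1ccccc1
Why: Imidazole-promoted O-silylation of the only hydroxyl group gives the acid-robust ether (future C3-O) that must outlast the TBS ether at C9-O; no stereocentre is involved.

Step 2
Reactants: 2 methyl 2-(TBDPS-oxy)acetate
Product: 3 2-(TBDPS-oxy)-N-methoxy-N-methylacetamide
Conditions: MeNH(OMe)·HCl, i-PrMgCl, THF, −20 → 0 °C; H2O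
Reagents that add atoms: N,O-dimethylhydroxylamine hydrochloride, CNOC.Cl
Why: Weinreb amidation of an ester with the magnesium amide made in situ gives an acyl donor that stops at the ketone stage.

Step 3
Reactants: 4 furfuryl alcohol
Product: 5 tert-butyl(furan-2-ylmethoxy)dimethylsilane
Conditions: TBSCl, imidazole, DMF, 0 °C → rt
Reagents that add atoms: tert-butyl(chloro)dimethylsilane, CC(C)(C)[Si](C)(C)Cl
Why: Standard O-silylation protects the future C9-O with a group that tolerates butyllithium and can later be removed beside TBDPS.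

Step 4
Reactants: 5 tert-butyl(furan-2-ylmethoxy)dimethylsilane; 3 2-(TBDPS-oxy)-N-methoxy-N-methylacetamide
Product: 7 1-[5-(TBSO-methyl)furan-2-yl]-2-(TBDPS-oxy)ethan-1-one, via 5-lithiofuran 6 (not isolated)
Conditions: n-BuLi, THF, −78 → 0 °C; then 3, −78 °C → rt; H2O
Reagents that add atoms: none
Why: α-Lithiation of the 2-substituted furan at its free C5 position is followed by Weinreb ketone synthesis, in which the chelated tetrahedral adduct prevents over-addition; this joins C4 to C5.

Step 5
Reactants: 7 furyl ketone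
Product: 8 (S)-1-[5-(TBSO-methyl)furan-2-yl]-2-(TBDPS-oxy)ethan-1-ol
Conditions: RuCl[(S,S)-TsDPEN](p-cymene) (1 mol %), HCO2H/Et3N 5:2, rt
Reagents that add atoms: none
Why: In this Noyori asymmetric transfer hydrogenation the furyl group takes the aryl position in the CH/π-organised six-membered transition state of the (S,S)-catalyst, which gives the (S)-carbinol (C4 as in 45).

Step 6
Reactants: 8 (S)-furyl carbinol
Product: 9 (2S)-6-hydroxy-6-(TBSO-methyl)-2-(TBDPSO-methyl)-2H-pyran-3(6H)-one (anomers)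
Conditions: NBS, NaHCO3, THF/H2O 4:1, 0 °C
Reagents that add atoms: water, O
Why: In the Achmatowicz rearrangement, bromonium-induced oxidative opening of the furan gives the Z-enedione, whose C8 ketone is captured by C4-OH; this forms the pyran ring and leaves C4 untouched.

Step 7
Reactants: 9 hemiketal pyranone
Product: 10 (2S,6S)-6-(TBSO-methyl)-2-(TBDPSO-methyl)-2H-pyran-3(6H)-one (2,6-cis)
Conditions: Et3SiH, TFA, CH2Cl2, −40 °C
Reagents that add atoms: none
Why: In this Kishi-type ionic reduction the silane hydride adds axially to the C8 oxocarbenium ion, so both CH2OSi groups end pseudo-equatorial (2,6-cis) and C9 is placed cis to C3.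

Step 8
Reactants: 10 cis-enone
Product: 11 (2S,6S)-3-methyl-6-(TBSO-methyl)-2-(TBDPSO-methyl)-3,6-dihydro-2H-pyran-3-ol (C5 epimers)
Conditions: MeLi, Et2O, −78 °C; H2O
Reagents that add atoms: methyllithium, [Li]C
Why: 1,2-Addition of a hard organolithium to the enone carbonyl installs C16, and the new carbinol centre is erased in the next step.

Step 9
Reactants: 11 tertiary allylic alcohol
Product: 12 (2R,6R)-2-(TBSO-methyl)-6-(TBDPSO-methyl)-5-methyl-2H-pyran-3(6H)-one (2,6-cis)
Conditions: IBX, DMSO, 55 °C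
Reagents that add atoms: none
Why: Oxidative 1,3-transposition of a cyclic tertiary allylic alcohol (Babler–Dauben type, IBX variant) moves the oxygen from C5 to C7 and creates C5(CH3)=C6 under neutral conditions; 2,6-cis is also the thermodynamic arrangement at the now enolisable C8.

Step 10
Reactants: 13 (E)-but-2-en-1-ol
Product: 14 (E)-but-2-en-1-yl methyl carbonate
Conditions: ClCO2Me, pyridine, CH2Cl2, 0 °C
Reagents that add atoms: methyl chloroformate, COC(=O)Cl
Why: O-Acylation with a chloroformate gives the ionisable allylic carbonate needed for π-allyl formation.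

Step 11
Reactants: 12 transposed enone; 14 crotyl methyl carbonate
Product: 16 (2R,6R)-2-[(S)-but-3-en-2-yl]-2-(TBSO-methyl)-6-(TBDPSO-methyl)-5-methyl-2H-pyran-3(6H)-one, via lithium dienolate 15 (not isolated)
Conditions: LiHMDS, THF, −78 °C; then 14, [Ir(cod)Cl]2 (2 mol %), Feringa-type phosphoramidite (4 mol %, pre-cyclometalated with n-PrNH2, enantiomer matched to the drawn C17), THF, −20 °C → rt; H2O
Reagents that add atoms: none
Why: Proposed new method: Ir-catalysed branched-selective allylic alkylation that uses the cross-conjugated α-oxygenated dienolate 15 as a fully substituted prochiral nucleophile - the cyclometalated Ir-phosphoramidite ionises 14 to a (π-crotyl)Ir(III) complex that is attacked outer-sphere at its substituted terminus, so the catalyst fixes C17; the only sp3 ring carbon of the flat dienolate (C4, with CH2OTBDPS on the upper face) forces C–C bond formation on the lower face, which fixes the tetrasubstituted C8 with C9 cis to C3; kinetic α'-deprotonation and the poor leaving ability of OTBS disfavour γ-alkylation and β-elimination; the closest known reaction type is Ir-catalysed allylic alkylation of unstabilised cyclic ketone enolates and of acyclic α-alkoxy ketone enolates, which has not been shown for pyranone dienolates or for an α-oxy quaternary centre next to a methyl-bearing stereocentre.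

Step 12
Reactants: 16 C8-quaternary pyranone
Product: 18 C19 aldehyde (vinyl of 16 replaced by CHO), via vicinal diol 17 (not isolated)
Conditions: OsO4 (2 mol %), NaIO4, 2,6-lutidine, dioxane/H2O, rt
Reagents that add atoms: sodium periodate, [Na+].[O-]I(=O)(=O)=O
Why: In this Lemieux–Johnson cleavage OsO4 dihydroxylates only the electron-rich monosubstituted vinyl group and not the electron-poor trisubstituted enone alkene, and periodate then cuts the diol to the C19 aldehyde.

Step 13
Reactants: 18 keto aldehyde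
Product: 19 C19 carboxylic acid
Conditions: NaClO2, NaH2PO4, 2-methylbut-2-ene, t-BuOH/H2O, 0 °C
Reagents that add atoms: sodium chlorite, [Na+].[O-]Cl=O
Why: Pinnick oxidation is buffered and chemoselective for the aldehyde, so the enone, the silyl ethers and the α-stereocentre C17 are left intact.

Step 14
Reactants: 19 keto acid
Product: 21 cis-fused dihydropyran γ-lactone (C3-OTBDPS; C9-OTBS; C4/C7/C8/C17 as in 45), via C7-hydroxy acid 20 (not isolated)
Conditions: NaBH4, CeCl3·7H2O, MeOH, −78 °C; then aq citric acid, rt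
Reagents that add atoms: none
Why: Luche 1,2-reduction is followed by acid-induced γ-lactonisation; hydride attacks C7=O anti to the pseudo-axial C17 branch on C8, so C7-O ends cis to C17, which is the epimer that closes the cis-fused lactone.

Step 15
Reactants: 21 bis-silyl lactone
Product: 22 C9 primary alcohol
Conditions: CSA (10 mol %), MeOH/CH2Cl2, 0 °C
Reagents that add atoms: none
Why: Acid-catalysed methanolysis cleaves the TBS ether far faster than the roughly hundred-fold more acid-stable TBDPS ether, and low temperature avoids translactonisation onto C9-OH.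

Step 16
Reactants: 22 C9 alcohol
Product: 23 West aldehyde (C9 formyl on C8)
Conditions: DMP, pyridine, CH2Cl2, 0 °C → rt
Reagents that add atoms: none
Why: Dess–Martin oxidation under neutral conditions gives a non-enolisable neopentyl aldehyde without touching the lactone or C17.

Step 17
Reactants: 24 cyclohexane-1,3-dione
Product: 25 2-methylcyclohexane-1,3-dione
Conditions: MeI, KOH, H2O/dioxane, reflux
Reagents that add atoms: iodomethane, CI
Why: C-Alkylation of the stabilised 1,3-dione enolate with a soft electrophile installs C15.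

Step 18
Reactants: 25 2-methylcyclohexane-1,3-dione; 26 allyl bromide
Product: 27 2-allyl-2-methylcyclohexane-1,3-dione
Conditions: aq NaOH, rt
Reagents that add atoms: none
Why: C-Allylation of the 2-substituted 1,3-dione enolate creates the prochiral quaternary carbon C1.

Step 19
Reactants: 27 prochiral dione
Product: 28 (2S,3S)-2-allyl-3-hydroxy-2-methylcyclohexan-1-one
Conditions: baker's yeast, D-glucose, H2O, 30 °C
Reagents that add atoms: none
Why: Enzymatic desymmetrising reduction of the prochiral 1,3-diketone reduces one enantiotopic carbonyl from one face to give the known (2S,3S)-ketol with OH cis to allyl, which sets C14 and C1 as in 45.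

Step 20
Reactants: 28 ketol
Product: 29 (1S,2S)-2-allyl-2-methyl-3-oxocyclohexyl acetate
Conditions: Ac2O, pyridine, DMAP (cat.), CH2Cl2, rt
Reagents that add atoms: acetic anhydride, CC(=O)OC(C)=O
Why: Acylation installs the final C14 acetate early, and this is safe because C1 is quaternary (no E1cB) and no later step of this branch uses strong base.

Step 21
Reactants: 29 allyl ketone
Product: 30 (E)-prop-1-enyl isomer
Conditions: RuHCl(CO)(PPh3)3 (5 mol %), toluene, 110 °C
Reagents that add atoms: none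
Why: Ru–H-catalysed alkene isomerisation (hydrometalation/β-hydride elimination) moves the terminal double bond next to the quaternary carbon, where it stops because no further β-hydrogen is available.

Step 22
Reactants: 30 propenyl ketone
Product: 32 C2 aldehyde (1S,2R)-2-formyl-2-methyl-3-oxocyclohexyl acetate, via secondary ozonide 31 (not isolated)
Conditions: O3, CH2Cl2, −78 °C; then Me2S, −78 °C → rt
Reagents that add atoms: ozone, [O-][O+]=O
Why: Ozonolysis with reductive work-up cleaves the only alkene and leaves one carbon (C2) on C1.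

Step 23
Reactants: 32 keto aldehyde
Product: 33 C2 primary alcohol
Conditions: NaBH4 (0.3 equiv), CH2Cl2/MeOH, −78 °C
Reagents that add atoms: none
Why: Chemoselective borohydride reduction takes the aldehyde much faster than the α-quaternary ketone at −78 °C, and the cold, quickly quenched medium avoids retro-aldol loss of C2 and acetyl migration.

Step 24
Reactants: 33 hydroxy ketone
Product: 34 C2-OTBS ketone
Conditions: TBSCl, imidazole, DMF, 0 °C
Reagents that add atoms: tert-butyl(chloro)dimethylsilane, CC(C)(C)[Si](C)(C)Cl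
Why: Prompt O-silylation of the primary alcohol blocks acyl migration and retro-aldol cleavage.

Step 25
Reactants: 34 ketone
Product: 35 C11-methylene ketone
Conditions: (CH2O)n, PhNH(Me)·TFA, THF, reflux
Reagents that add atoms: formaldehyde (as paraformaldehyde), C=O
Why: Mannich-type α-methylenation with an ammonium trifluoroacetate can occur only at C11, the sole enolisable position, and it installs C20 without strong base.

Step 26
Reactants: 35 exo-methylene ketone
Product: 36 C10 allylic alcohol (C10 epimers)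
Conditions: NaBH4, CeCl3·7H2O, MeOH, 0 °C
Reagents that add atoms: none
Why: Luche reduction gives clean 1,2-reduction of the enone, and the carbinol configuration is lost in the next step.

Step 27
Reactants: 36 allylic alcohol
Product: 37 East allylsilane (C10=C11, C20-TMS)
Conditions: Me3Si–SiMe3, Pd(BF4)2(MeCN)4 (5 mol %), DMSO/MeOH, 50 °C
Reagents that add atoms: hexamethyldisilane, C[Si](C)(C)[Si](C)(C)C
Why: Pd-catalysed allylic C–OH silylation with a disilane proceeds through a π-allyl complex that is silylated at its unhindered terminus C20, which gives the linear allylsilane with the endocyclic C10=C11 bond.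

Step 28
Reactants: 23 West aldehyde; 37 East allylsilane
Product: 38 coupled homoallylic alcohol (C9-OH; C11=C20; C9/C10 as in 45)
Conditions: BF3·OEt2, CH2Cl2, −78 °C; H2O
Reagents that add atoms: none
Why: In this Hosomi–Sakurai allylation (SE2') the aldehyde attacks C10 on the ring face opposite the pseudo-axial CH2OTBS group, placing C9 cis to CH3-15; the non-chelating Lewis acid enforces polar Felkin–Anh attack (C8–O anti to the nucleophile, passing C7) through an open antiperiplanar transition state, whose syn preference matches the required 9,10-relationship.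

Step 29
Reactants: 38 C9 alcohol
Product: 39 9,14-diacetate
Conditions: Ac2O, Et3N, DMAP, CH2Cl2, rt
Reagents that add atoms: acetic anhydride, CC(=O)OC(C)=O
Why: DMAP-catalysed acylation installs the final C9 acetate and removes the risk of translactonisation.

Step 30
Reactants: 39 bis-silyl ether
Product: 40 C2,C3 bis-primary diol
Conditions: HF·pyridine, pyridine, THF, 0 °C → rt
Reagents that add atoms: none
Why: Buffered fluoride desilylation removes both primary silyl ethers while the acetates, the lactone and both alkenes survive the mildly acidic medium.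

Step 31
Reactants: 40 diol
Product: 41 C2,C3 dialdehyde
Conditions: DMP, pyridine, CH2Cl2, 0 °C
Reagents that add atoms: none
Why: Double Dess–Martin oxidation under buffered neutral conditions avoids epimerisation or conjugation at the allylic α-alkoxy centre C4; the product is used at once.

Step 32
Reactants: 41 dialdehyde
Product: 42 macrocyclic trans-2,3-bis(TMS-oxy) diene (all centres as in 45)
Conditions: Cp2Ti(Ph)Cl (10 mol %), Zn, Me3SiCl, THF, rt, 41 added over 12 h (final 2 mM); pH 7 work-up
Reagents that add atoms: chlorotrimethylsilane, C[Si](C)(C)Cl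
Why: Proposed new method: Ti(III)-catalysed ring-closing pinacol coupling applied to a medium ring - Zn-generated Cp2TiPh reduces both aldehydes to bulky titanoxy ketyls that couple with the two OTi groups anti, which gives the trans (threo) diol; the flipped half-chair of the dihydropyran places C3 and C9 pseudo-axial, so the two formyl groups are within bonding distance and each reacts on its outer face (predicted 2R,3S); Me3SiCl releases the catalyst and delivers the bis-TMS ether directly; the closest known reaction types are the Ti(III)-catalysed trans-selective cyclisation of 1,5- and 1,6-dialdehydes and the stoichiometric low-valent Ti or SmI2 pinacol closures of the taxane eight-membered ring.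

Step 33
Reactants: 42 diene
Product: 43 11,20-epoxide
Conditions: mCPBA (1.05 equiv), CH2Cl2, −10 °C
Reagents that add atoms: 3-chloroperbenzoic acid, OOC(=O)c1cccc(Cl)c1
Why: In this Prilezhaev epoxidation C11=C20 is the only electron-rich alkene, because C5=C6 carries two allylic C–O bonds and is shielded by the bridge; the peracid attacks from the equatorial α-face away from the axial CH3-15, which puts the oxygen equatorial (C11 as in 45).

Step 34
Reactants: 43 epoxide
Product: 44 6-chloro-5(16)-ene
Conditions: Ca(OCl)2, CO2 (s), CH2Cl2/H2O, 0 °C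
Reagents that add atoms: calcium hypochlorite, [Ca+2].[O-]Cl.[O-]Cl
Why: In this ene-type allylic chlorination with HOCl (the same reactivity that turns prenyl acetate into 2-chloro-3-methylbut-3-enyl acetate), Cl+ adds to C6 on the outer face because the inner face lies under the C1–C3 bridge; the developing tertiary cation at C5 then loses a proton from C16, which sets C6 and the exocyclic alkene.

Step 35
Reactants: 44 bis-TMS ether
Product: 45 target CNP0340728.1
Conditions: citric acid (cat.), MeOH, 0 °C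
Reagents that add atoms: none
Why: Mild acid-catalysed methanolysis of the labile TMS ethers frees the 2,3-diol without opening the oxirane, ionising the allylic chloride or cleaving the acetates.

## Compound list
1 | methyl glycolate | COC(=O)CO | starting material
2 | methyl 2-(TBDPS-oxy)acetate | COC(=O)CO[Si](c1ccccc1)(c1ccccc1)C(C)(C)C | intermediate
3 | 2-(TBDPS-oxy)-N-methoxy-N-methylacetamide (C3–C4 unit) | CON(C)C(=O)CO[Si](c1ccccc1)(c1ccccc1)C(C)(C)C | intermediate
4 | furfuryl alcohol | OCc1ccco1 | starting material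
5 | tert-butyl(furan-2-ylmethoxy)dimethylsilane | CC(C)(C)[Si](C)(C)OCc1ccco1 | intermediate
6 | [5-(TBSO-methyl)furan-2-yl]lithium (not isolated) | [Li]c1ccc(CO[Si](C)(C)C(C)(C)C)o1 | intermediate
7 | 1-[5-(TBSO-methyl)furan-2-yl]-2-(TBDPS-oxy)ethan-1-one | O=C(CO[Si](c1ccccc1)(c1ccccc1)C(C)(C)C)c1ccc(CO[Si](C)(C)C(C)(C)C)o1 | intermediate
8 | (S)-1-[5-(TBSO-methyl)furan-2-yl]-2-(TBDPS-oxy)ethan-1-ol | O[C@@H](CO[Si](c1ccccc1)(c1ccccc1)C(C)(C)C)c1ccc(CO[Si](C)(C)C(C)(C)C)o1 | intermediate
9 | (2S)-6-hydroxy-6-(TBSO-methyl)-2-(TBDPSO-methyl)-2H-pyran-3(6H)-one, anomer mixture | O=C1C=CC(O)(CO[Si](C)(C)C(C)(C)C)O[C@H]1CO[Si](c1ccccc1)(c1ccccc1)C(C)(C)C | intermediate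
10 | (2S,6S)-6-(TBSO-methyl)-2-(TBDPSO-methyl)-2H-pyran-3(6H)-one, 2,6-cis | O=C1C=C[C@@H](CO[Si](C)(C)C(C)(C)C)O[C@H]1CO[Si](c1ccccc1)(c1ccccc1)C(C)(C)C | intermediate
11 | (2S,6S)-3-methyl-6-(TBSO-methyl)-2-(TBDPSO-methyl)-3,6-dihydro-2H-pyran-3-ol, epimers at the carbinol carbon | CC1(O)C=C[C@@H](CO[Si](C)(C)C(C)(C)C)O[C@H]1CO[Si](c1ccccc1)(c1ccccc1)C(C)(C)C | intermediate
12 | (2R,6R)-2-(TBSO-methyl)-6-(TBDPSO-methyl)-5-methyl-2H-pyran-3(6H)-one, 2,6-cis | CC1=CC(=O)[C@@H](CO[Si](C)(C)C(C)(C)C)O[C@H]1CO[Si](c1ccccc1)(c1ccccc1)C(C)(C)C | intermediate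
13 | (E)-but-2-en-1-ol | C/C=C/CO | starting material
14 | (E)-but-2-en-1-yl methyl carbonate | C/C=C/COC(=O)OC | intermediate
15 | lithium dienolate of 12, C7(OLi)=C8 (not isolated) | CC1=CC(O[Li])=C(CO[Si](C)(C)C(C)(C)C)O[C@H]1CO[Si](c1ccccc1)(c1ccccc1)C(C)(C)C | intermediate
16 | (2R,6R)-2-[(S)-but-3-en-2-yl]-2-(TBSO-methyl)-6-(TBDPSO-methyl)-5-methyl-2H-pyran-3(6H)-one; C4, C8, C17 as in 45 | CC1=CC(=O)[C@](CO[Si](C)(C)C(C)(C)C)([C@@H](C)C=C)O[C@H]1CO[Si](c1ccccc1)(c1ccccc1)C(C)(C)C | intermediate
17 | vicinal diol from the vinyl group of 16 (not isolated) | CC1=CC(=O)[C@](CO[Si](C)(C)C(C)(C)C)([C@@H](C)C(O)CO)O[C@H]1CO[Si](c1ccccc1)(c1ccccc1)C(C)(C)C | intermediate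
18 | keto aldehyde, C19 = CHO; C4, C8, C17 as in 45 | CC1=CC(=O)[C@](CO[Si](C)(C)C(C)(C)C)([C@@H](C)C=O)O[C@H]1CO[Si](c1ccccc1)(c1ccccc1)C(C)(C)C | intermediate
19 | keto acid, C19 = CO2H; C4, C8, C17 as in 45 | CC1=CC(=O)[C@](CO[Si](C)(C)C(C)(C)C)([C@@H](C)C(=O)O)O[C@H]1CO[Si](c1ccccc1)(c1ccccc1)C(C)(C)C | intermediate
20 | C7-hydroxy acid, C7-OH cis to the C17 branch (not isolated) | CC1=C[C@H](O)[C@](CO[Si](C)(C)C(C)(C)C)([C@@H](C)C(=O)O)O[C@H]1CO[Si](c1ccccc1)(c1ccccc1)C(C)(C)C | intermediate
21 | 3,6-dihydro-2H-pyran cis-fused at C7–C8 to the α-methyl-γ-butyrolactone; C3-OTBDPS, C9-OTBS; C4, C7, C8, C17 as in 45 | CC1=C[C@@H]2OC(=O)[C@H](C)[C@]2(CO[Si](C)(C)C(C)(C)C)O[C@H]1CO[Si](c1ccccc1)(c1ccccc1)C(C)(C)C | intermediate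
22 | C9 primary alcohol of 21 | CC1=C[C@@H]2OC(=O)[C@H](C)[C@]2(CO)O[C@H]1CO[Si](c1ccccc1)(c1ccccc1)C(C)(C)C | intermediate
23 | West aldehyde, C9 = CHO on C8; C4, C7, C8, C17 as in 45 | CC1=C[C@@H]2OC(=O)[C@H](C)[C@]2(C=O)O[C@H]1CO[Si](c1ccccc1)(c1ccccc1)C(C)(C)C | intermediate
24 | cyclohexane-1,3-dione | O=C1CCCC(=O)C1 | starting material
25 | 2-methylcyclohexane-1,3-dione | CC1C(=O)CCCC1=O | intermediate
26 | allyl bromide | C=CCBr | starting material
27 | 2-allyl-2-methylcyclohexane-1,3-dione | C=CCC1(C)C(=O)CCCC1=O | intermediate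
28 | (2S,3S)-2-allyl-3-hydroxy-2-methylcyclohexan-1-one (OH cis to allyl) | O=C1CCC[C@H](O)[C@]1(C)CC=C | intermediate
29 | (1S,2S)-2-allyl-2-methyl-3-oxocyclohexyl acetate; C1, C14 as in 45 | O=C1CCC[C@H](OC(C)=O)[C@]1(C)CC=C | intermediate
30 | (E)-prop-1-enyl isomer of 29 | O=C1CCC[C@H](OC(C)=O)[C@]1(C)/C=C/C | intermediate
31 | secondary ozonide (1,2,4-trioxolane) of 30 (not isolated) | O=C1CCC[C@H](OC(C)=O)[C@]1(C)C1OOC(C)O1 | intermediate
32 | (1S,2R)-2-formyl-2-methyl-3-oxocyclohexyl acetate (C2 = CHO) | O=C1CCC[C@H](OC(C)=O)[C@]1(C)C=O | intermediate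
33 | 2-(hydroxymethyl)-2-methyl-3-oxocyclohexyl acetate; C1, C14 as in 45 | O=C1CCC[C@H](OC(C)=O)[C@]1(C)CO | intermediate
34 | C2-OTBS ether of 33 | O=C1CCC[C@H](OC(C)=O)[C@]1(C)CO[Si](C)(C)C(C)(C)C | intermediate
35 | 4-methylene-3-oxo analogue of 34 (C11=C20, C10=O) | O=C1C(=C)CC[C@H](OC(C)=O)[C@]1(C)CO[Si](C)(C)C(C)(C)C | intermediate
36 | C10 allylic alcohol of 35, C10 epimers | OC1C(=C)CC[C@H](OC(C)=O)[C@]1(C)CO[Si](C)(C)C(C)(C)C | intermediate
37 | East allylsilane: cyclohex-3-enyl acetate with C11-CH2TMS, C10=C11, C1(CH3)(CH2OTBS); C1, C14 as in 45 | C[Si](C)(C)CC1=C[C@@](C)(CO[Si](C)(C)C(C)(C)C)[C@@H](OC(C)=O)CC1 | intermediate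
38 | coupled alcohol: C9-OH, C11=C20, C2-OTBS, C3-OTBDPS; C1, C4, C7–C10, C14, C17 as in 45 | CC1=C[C@@H]2OC(=O)[C@H](C)[C@]2([C@@H](O)[C@H]3C(=C)CC[C@H](OC(C)=O)[C@]3(C)CO[Si](C)(C)C(C)(C)C)O[C@H]1CO[Si](c1ccccc1)(c1ccccc1)C(C)(C)C | intermediate
39 | 9,14-diacetate of 38 | CC1=C[C@@H]2OC(=O)[C@H](C)[C@]2([C@@H](OC(C)=O)[C@H]3C(=C)CC[C@H](OC(C)=O)[C@]3(C)CO[Si](C)(C)C(C)(C)C)O[C@H]1CO[Si](c1ccccc1)(c1ccccc1)C(C)(C)C | intermediate
40 | seco diol (C2H2OH, C3H2OH) | CC1=C[C@@H]2OC(=O)[C@H](C)[C@]2([C@@H](OC(C)=O)[C@H]3C(=C)CC[C@H](OC(C)=O)[C@]3(C)CO)O[C@H]1CO | intermediate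
41 | seco dialdehyde (C2HO, C3HO) | CC1=C[C@@H]2OC(=O)[C@H](C)[C@]2([C@@H](OC(C)=O)[C@H]3C(=C)CC[C@H](OC(C)=O)[C@]3(C)C=O)O[C@H]1C=O | intermediate
42 | macrocycle: trans-2,3-bis(TMS-oxy), C5(CH3)=C6, C11=C20; all centres as in 45 | CC1=C[C@@H]2OC(=O)[C@H](C)[C@]23O[C@H]1[C@@H](O[Si](C)(C)C)[C@H](O[Si](C)(C)C)[C@@]1(C)[C@@H](OC(C)=O)CCC(=C)[C@@H]1[C@@H]3OC(C)=O | intermediate
43 | 11,20-epoxide of 42 (O equatorial, C11 as in 45) | CC1=C[C@@H]2OC(=O)[C@H](C)[C@]23O[C@H]1[C@@H](O[Si](C)(C)C)[C@H](O[Si](C)(C)C)[C@@]1(C)[C@@H](OC(C)=O)CC[C@]4(CO4)[C@@H]1[C@@H]3OC(C)=O | intermediate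
44 | 6-chloro-5(16)-ene, 2,3-bis-TMS ether of 45 | C=C1[C@H](Cl)[C@@H]2OC(=O)[C@H](C)[C@]23O[C@H]1[C@@H](O[Si](C)(C)C)[C@H](O[Si](C)(C)C)[C@@]1(C)[C@@H](OC(C)=O)CC[C@]4(CO4)[C@@H]1[C@@H]3OC(C)=O | intermediate
45 | CNP0340728.1, (1S,2R,3S,4R,6S,7R,8R,9S,10S,11R,14S,17R) in briarane numbering | C=C1[C@H]2O[C@]3([C@@H](C)C(=O)O[C@H]3[C@H]1Cl)[C@@H](OC(C)=O)[C@H]1[C@]3(CC[C@H](OC(C)=O)[C@]1(C)[C@@H](O)[C@@H]2O)CO3 | target

## Counts
Total step count: 35.
Longest linear sequence: 22 steps (1→2→3→7→8→9→10→11→12→16→18→19→21→22→23→38→39→40→41→42→43→44→45).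

## The three steps most likely to fail

**Step 11 (new Ir allylation).** Possible failures are O-allylation, linear product, β-elimination of OTBS, or poor C8/C17 control.

The fallback sets out from 12 and comes back at 21. It uses only known chemistry and builds C17–CH3 separately:
- The same dienolate is trapped on oxygen with allyl chloroformate to give the allyl dienol carbonate F1.
- Pd2(dba)3/(S)-t-Bu-PHOX-catalysed decarboxylative allylic alkylation (Tsuji type, known for ketones bearing α-CH2OSiR3) gives the C8-allyl ketone F2. The face is again ruled by C4.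
- Lemieux–Johnson cleavage gives the aldehyde F3, and Pinnick oxidation gives the acid F4.
- Luche reduction with lactonisation gives the 17-nor-methyl lactone F5.
- LDA/MeI at −78 °C methylates the open convex face and gives the 17-epi lactone F6.
- A second deprotonation gives the lithium enolate F7. A quench with a bulky phenol protonates the same convex face, which turns the methyl group to the natural side and gives 21.

**Step 28 (Hosomi–Sakurai union).** The new bond lies between two carbons that each neighbour a quaternary centre, so the allylsilane may be too unreactive.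

The fallback sets out from 36 (with 23) and comes back at 38:
- Appel bromination with allylic shift (CBr4, PPh3) gives the primary allylic bromide F8.
- A CrCl2-mediated Nozaki–Hiyama allylation of 23 uses a far more reactive nucleophile. It attacks the same ring face (C10 as in 45), but through a closed chair gives the 9,10-anti product, the 9-epi alcohol F9.
- DMP oxidation gives the β,γ-unsaturated C9 ketone F10.
- Chelation-controlled reduction with Zn(BH4)2 (C8-O/C9=O chelate, hydride from the C7 side) gives 38.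

**Step 32 (new Ti-catalysed medium-ring pinacol).** Possible failures are oligomerisation, simple reduction of the aldehydes, or the wrong diol diastereomer.

The fallback sets out from 41 and comes back at 42. It accepts a cis-selective closure and corrects one centre afterwards:
- Stoichiometric SmI2 (THF, t-BuOH, high dilution) closes the ring by chelated ketyl–aldehyde addition to the cis-diol F11 (C2 as in 45, C3 epimeric).
- Tf2O/pyridine sulfonylates the less hindered C3-OH to give the C3 triflate F12.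
- Bu4NNO2 displaces it with inversion (Lattrell–Dax) to the C3 nitrite ester F13, which hydrolyses on work-up to the trans-diol F14.
- TMSCl/imidazole gives 42.

## Further compounds
F1 | step 11 | allyl dienol carbonate of 12 | CC1=CC(OC(=O)OCC=C)=C(CO[Si](C)(C)C(C)(C)C)O[C@H]1CO[Si](c1ccccc1)(c1ccccc1)C(C)(C)C
F2 | step 11 | C8-allyl ketone (C8 as in 45) | CC1=CC(=O)[C@](CO[Si](C)(C)C(C)(C)C)(CC=C)O[C@H]1CO[Si](c1ccccc1)(c1ccccc1)C(C)(C)C
F3 | step 11 | C8-CH2CHO keto aldehyde | CC1=CC(=O)[C@](CO[Si](C)(C)C(C)(C)C)(CC=O)O[C@H]1CO[Si](c1ccccc1)(c1ccccc1)C(C)(C)C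
F4 | step 11 | C8-CH2CO2H keto acid | CC1=CC(=O)[C@](CO[Si](C)(C)C(C)(C)C)(CC(=O)O)O[C@H]1CO[Si](c1ccccc1)(c1ccccc1)C(C)(C)C
F5 | step 11 | 17-nor-methyl lactone | CC1=C[C@@H]2OC(=O)C[C@]2(CO[Si](C)(C)C(C)(C)C)O[C@H]1CO[Si](c1ccccc1)(c1ccccc1)C(C)(C)C
F6 | step 11 | 17-epi lactone (17-epimer of 21) | CC1=C[C@@H]2OC(=O)[C@@H](C)[C@]2(CO[Si](C)(C)C(C)(C)C)O[C@H]1CO[Si](c1ccccc1)(c1ccccc1)C(C)(C)C
F7 | step 11 | lithium enolate of F6 | CC1=C[C@@H]2OC(O[Li])=C(C)[C@]2(CO[Si](C)(C)C(C)(C)C)O[C@H]1CO[Si](c1ccccc1)(c1ccccc1)C(C)(C)C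
F8 | step 28 | primary allylic bromide (C20-Br, C10=C11) | BrCC1=C[C@@](C)(CO[Si](C)(C)C(C)(C)C)[C@@H](OC(C)=O)CC1
F9 | step 28 | 9-epi alcohol (9-epimer of 38) | CC1=C[C@@H]2OC(=O)[C@H](C)[C@]2([C@H](O)[C@H]3C(=C)CC[C@H](OC(C)=O)[C@]3(C)CO[Si](C)(C)C(C)(C)C)O[C@H]1CO[Si](c1ccccc1)(c1ccccc1)C(C)(C)C
F10 | step 28 | C9 ketone | CC1=C[C@@H]2OC(=O)[C@H](C)[C@]2(C(=O)[C@H]3C(=C)CC[C@H](OC(C)=O)[C@]3(C)CO[Si](C)(C)C(C)(C)C)O[C@H]1CO[Si](c1ccccc1)(c1ccccc1)C(C)(C)C
F11 | step 32 | macrocyclic cis-2,3-diol (3-epi) | CC1=C[C@@H]2OC(=O)[C@H](C)[C@]23O[C@H]1[C@H](O)[C@H](O)[C@@]1(C)[C@@H](OC(C)=O)CCC(=C)[C@@H]1[C@@H]3OC(C)=O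
F12 | step 32 | C3 triflate of F11 | CC1=C[C@@H]2OC(=O)[C@H](C)[C@]23O[C@H]1[C@H](OS(=O)(=O)C(F)(F)F)[C@H](O)[C@@]1(C)[C@@H](OC(C)=O)CCC(=C)[C@@H]1[C@@H]3OC(C)=O
F13 | step 32 | C3 nitrite ester (C3 inverted, as in 45) | CC1=C[C@@H]2OC(=O)[C@H](C)[C@]23O[C@H]1[C@@H](ON=O)[C@H](O)[C@@]1(C)[C@@H](OC(C)=O)CCC(=C)[C@@H]1[C@@H]3OC(C)=O
F14 | step 32 | macrocyclic trans-2,3-diol (free diol of 42) | CC1=C[C@@H]2OC(=O)[C@H](C)[C@]23O[C@H]1[C@@H](O)[C@H](O)[C@@]1(C)[C@@H](OC(C)=O)CCC(=C)[C@@H]1[C@@H]3OC(C)=O
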